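Hardest feature: five oxygens sit in five different states on one flavonol. Free 5-OH and 7-OH (7-OH is the most acidic) stand beside acid-, heat- and H2-sensitive 3-O- and 4'-O-prenyl ethers, and the OMe is at C8, not C6.
Cuts: ring A is dismantled completely (C4a–C5, then C6–C7, then C7–C8), followed by C2–C1' and the three O–alkyl bonds. What remains is kojic acid.
Enabling feature: O1, C2, C3–O, C4=O, C4a–H and C8a of ring C, plus the exocyclic C8–O, map atom for atom onto kojic acid. The meta (polyketide) oxygens on C5 and C7 make C7–C6–C5 a malonyl unit, so C4a=C8a–C8=C7(OH)–C6H=C5=O is a dienylketene that closes to ring A along the C4a→C5 line of the chalcone synthase Claisen cyclisation.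
Forward: ring C is bought and ring B is joined by Suzuki coupling. Both prenyl groups and the methyl group are placed while no phenol exists, then C7 (CO2) and C6–C5 (Meldrum's acid) are added. Ring A forms last with its two OH groups already free, so no protecting group is used.
Stereochemistry: the target has none. The C8 centre of 10, 12 and 13 and the C4a centre of 15 are racemic and vanish on aromatisation.

Key step: step 8

Remark: the target SMILES has no stereocentre and no stereogenic double bond, so the compound is achiral and the demand for a single enantiomer needs no action. Prenyl means 3-methylbut-2-en-1-yl, and flavone atom numbers (C2 to C8a) are used for all intermediates.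

Step 1
Reactants: 1 kojic acid [5-hydroxy-2-(hydroxymethyl)-4H-pyran-4-one]
Product: 2 6-bromokojic acid [2-bromo-3-hydroxy-6-(hydroxymethyl)-4H-pyran-4-one]
Conditions: NBS, DMF, 0 °C to rt
Reagents that add atoms: N-bromosuccinimide, O=C1CCC(=O)N1Br
Why: Electrophilic halogenation of the enol occurs at the only ring position ortho to the enolic OH, the site where kojic acid takes up electrophiles in general, and this marks the future C2 for arylation.

Step 2
Reactants: 2 6-bromokojic acid; 3 prenyl bromide (1-bromo-3-methylbut-2-ene)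
Product: 4 2-bromo-6-(hydroxymethyl)-3-(prenyloxy)-4H-pyran-4-one
Conditions: K2CO3, DMF, rt
Reagents that add atoms: none
Why: In this Williamson ether synthesis, carbonate deprotonates only the acidic enolic OH and not the primary alcohol, and SN2 attack on the primary allylic bromide puts the final 3-O-prenyl group in place.

Step 3
Reactants: 5 4-hydroxyphenylboronic acid pinacol ester; 3 prenyl bromide
Product: 6 4-(prenyloxy)phenylboronic acid pinacol ester
Conditions: K2CO3, DMF, rt
Reagents that add atoms: none
Why: This is a Williamson ether synthesis on the phenol, and the pinacol boronate tolerates carbonate in dry DMF.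

Step 4
Reactants: 4 2-bromo-6-(hydroxymethyl)-3-(prenyloxy)-4H-pyran-4-one; 6 4-(prenyloxy)phenylboronic acid pinacol ester
Product: 7 6-(hydroxymethyl)-3-(prenyloxy)-2-[4-(prenyloxy)phenyl]-4H-pyran-4-one
Conditions: Pd(dppf)Cl2 (cat.), K2CO3, 1,4-dioxane/H2O, 80 °C
Reagents that add atoms: none
Why: In this Suzuki–Miyaura coupling the C2–Br bond is a vinylogous acyl bromide that adds readily to Pd(0), while prenyl ethers and the free primary alcohol are tolerated under carbonate conditions.

Step 5
Reactants: 7 6-(hydroxymethyl)-3-(prenyloxy)-2-[4-(prenyloxy)phenyl]-4H-pyran-4-one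
Product: 8 6-(methoxymethyl)-3-(prenyloxy)-2-[4-(prenyloxy)phenyl]-4H-pyran-4-one
Conditions: MeI, Ag2O, 4 Å MS, CH2Cl2, rt, dark
Reagents that add atoms: iodomethane, CI
Why: Purdie methylation etherifies the primary alcohol without a soluble strong base, so the acidic C8–H bonds are not deprotonated and C-methylated, and it avoids the hard methylating agents that would O-methylate the pyranone carbonyl.

Step 6
Reactants: 8 6-(methoxymethyl)-3-(prenyloxy)-2-[4-(prenyloxy)phenyl]-4H-pyran-4-one
Product: 10 (±)-2-methoxy-2-{4-oxo-5-(prenyloxy)-6-[4-(prenyloxy)phenyl]-4H-pyran-2-yl}acetic acid, via lithium dienolate 9 (not isolated)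
Conditions: LiHMDS, THF, −78 °C; dry CO2, −78 to −20 °C; cold dilute HCl to pH 3; used at once
Reagents that add atoms: carbon dioxide, O=C=O
Why: This is lateral (vinylogous) lithiation of a 2-alkyl-4-pyranone followed by carboxylation, in which the C8–H bonds are acidified by the methoxy group and by conjugation with C4=O, the extended dienolate 9 reacts at its exocyclic γ-carbon so that the pyranone is restored, and the new C8 centre forms racemic without consequence because it is erased in step 8.

Step 7
Reactants: 10 (±)-2-methoxy-2-{4-oxo-5-(prenyloxy)-6-[4-(prenyloxy)phenyl]-4H-pyran-2-yl}acetic acid; 11 Meldrum's acid (2,2-dimethyl-1,3-dioxane-4,6-dione)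
Product: 12 (±)-5-(1-hydroxy-2-methoxy-2-{4-oxo-5-(prenyloxy)-6-[4-(prenyloxy)phenyl]-4H-pyran-2-yl}ethylidene)-2,2-dimethyl-1,3-dioxane-4,6-dione
Conditions: DCC, DMAP, CH2Cl2, 0 °C to rt; cold aq. KHSO4 wash
Reagents that add atoms: none
Why: Carbodiimide/DMAP C-acylation of Meldrum's acid, the first half of the Oikawa–Yonemitsu sequence, is reliable for arylacetic-type acids with acidic α-hydrogens and runs under near-neutral conditions that leave the prenyl ethers alone.

Step 8
Reactants: 12 (±)-5-(1-hydroxy-2-methoxy-2-{4-oxo-5-(prenyloxy)-6-[4-(prenyloxy)phenyl]-4H-pyran-2-yl}ethylidene)-2,2-dimethyl-1,3-dioxane-4,6-dione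
Product: 16 5,7-dihydroxy-8-methoxy-3,4'-diprenyloxyflavone (target), via acylketene 13 (not isolated), via dienylketene 14 (not isolated), via cyclohexadienone 15 (not isolated)
Conditions: dry PhMe, slow addition of 12 to the refluxing solvent (110 °C), high dilution (ca. 2 mM), N2
Reagents that add atoms: none
Why: Proposed new method: heat expels acetone and CO2 from 12, as in the second half of the Oikawa–Yonemitsu β-keto ester synthesis, and gives acylketene 13, whose doubly activated C8–H (α to C7=O and vinylogously α to C4=O) tautomerises to the (Z)-enol 14, the dienylketene C4a=C8a–C8=C7–C6=C5=O. Ring A closes by thermal disrotatory 6π electrocyclisation, which is equally a six-membered C-acylation of C4a (the nucleophilic α-carbon of the vinylogous ester O1–C8a=C4a–C4=O) by ketene carbon C5, and the resulting 15 enolises at once to the arene 16 with its chelated 5-OH and free 7-OH. The closest known reaction types are the terminal dienylketene closure of the Danheiser, Moore and Dötz benzannulations and the Claisen cyclisation of the tetraketide in chalcone synthase, and the new element is closure of a Meldrum's-acid-derived ketene onto C3 of a γ-pyranone. No stereocentre is made, and the racemic C8 centre of 12 and 13 and the C4a centre of 15 are erased by aromatisation. Regiochemistry needs no control, because C4a is the only carbon within reach of C5 and C8 already carries its OMe, so a 6-methoxy isomer cannot arise; the selectivity that is needed is intramolecular over intermolecular capture of the ketene, which slow addition at high dilution should secure, and O-acylation by product phenols should be reversible at this temperature. The medium is neutral and 110 °C lies below the onset of aryl prenyl ether Claisen rearrangement, so both prenyl ethers should persist and the two phenols appear unprotected.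

Compound list
1 | kojic acid [5-hydroxy-2-(hydroxymethyl)-4H-pyran-4-one] | OCc1cc(=O)c(O)co1 | starting material
2 | 6-bromokojic acid [2-bromo-3-hydroxy-6-(hydroxymethyl)-4H-pyran-4-one] | OCc1cc(=O)c(O)c(Br)o1 | intermediate
3 | prenyl bromide (1-bromo-3-methylbut-2-ene) | CC(C)=CCBr | starting material
4 | 2-bromo-6-(hydroxymethyl)-3-(prenyloxy)-4H-pyran-4-one | OCc1cc(=O)c(OCC=C(C)C)c(Br)o1 | intermediate
5 | 4-hydroxyphenylboronic acid pinacol ester | Oc1ccc(cc1)B1OC(C)(C)C(C)(C)O1 | starting material
6 | 4-(prenyloxy)phenylboronic acid pinacol ester | CC(C)=CCOc1ccc(cc1)B1OC(C)(C)C(C)(C)O1 | intermediate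
7 | 6-(hydroxymethyl)-3-(prenyloxy)-2-[4-(prenyloxy)phenyl]-4H-pyran-4-one | OCc1cc(=O)c(OCC=C(C)C)c(-c2ccc(OCC=C(C)C)cc2)o1 | intermediate
8 | 6-(methoxymethyl)-3-(prenyloxy)-2-[4-(prenyloxy)phenyl]-4H-pyran-4-one | COCc1cc(=O)c(OCC=C(C)C)c(-c2ccc(OCC=C(C)C)cc2)o1 | intermediate
9 | lithium 2-(methoxymethylidene)-5-(prenyloxy)-6-[4-(prenyloxy)phenyl]-2H-pyran-4-olate (delocalised dienolate) | COC=C1C=C([O-])C(OCC=C(C)C)=C(-c2ccc(OCC=C(C)C)cc2)O1.[Li+] | intermediate
10 | (±)-2-methoxy-2-{4-oxo-5-(prenyloxy)-6-[4-(prenyloxy)phenyl]-4H-pyran-2-yl}acetic acid (racemic) | COC(C(=O)O)c1cc(=O)c(OCC=C(C)C)c(-c2ccc(OCC=C(C)C)cc2)o1 | intermediate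
11 | Meldrum's acid (2,2-dimethyl-1,3-dioxane-4,6-dione) | CC1(C)OC(=O)CC(=O)O1 | starting material
12 | (±)-5-(1-hydroxy-2-methoxy-2-{4-oxo-5-(prenyloxy)-6-[4-(prenyloxy)phenyl]-4H-pyran-2-yl}ethylidene)-2,2-dimethyl-1,3-dioxane-4,6-dione (racemic) | COC(C(O)=C1C(=O)OC(C)(C)OC1=O)c1cc(=O)c(OCC=C(C)C)c(-c2ccc(OCC=C(C)C)cc2)o1 | intermediate
13 | (±)-4-methoxy-4-{4-oxo-5-(prenyloxy)-6-[4-(prenyloxy)phenyl]-4H-pyran-2-yl}but-1-ene-1,3-dione (acylketene, racemic) | COC(C(=O)C=C=O)c1cc(=O)c(OCC=C(C)C)c(-c2ccc(OCC=C(C)C)cc2)o1 | intermediate
14 | (Z)-3-hydroxy-4-methoxy-4-{4-oxo-5-(prenyloxy)-6-[4-(prenyloxy)phenyl]-4H-pyran-2-yl}buta-1,3-dien-1-one (dienylketene) | CO/C(c1cc(=O)c(OCC=C(C)C)c(-c2ccc(OCC=C(C)C)cc2)o1)=C(O)/C=C=O | intermediate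
15 | (±)-7-hydroxy-8-methoxy-3-(prenyloxy)-2-[4-(prenyloxy)phenyl]-4aH-chromene-4,5-dione (keto tautomer of the target, racemic) | COC1=C2OC(-c3ccc(OCC=C(C)C)cc3)=C(OCC=C(C)C)C(=O)C2C(=O)C=C1O | intermediate
16 | 5,7-dihydroxy-8-methoxy-3,4'-diprenyloxyflavone | COc1c(O)cc(O)c2c(=O)c(OCC=C(C)C)c(-c3ccc(OCC=C(C)C)cc3)oc12 | target

Total step count: 8
Longest linear sequence: 7 (steps 1, 2, 4, 5, 6, 7, 8)

Steps most likely to fail

1. Step 8 (Proposed new method). Intermolecular consumption of the ketene may outrun tautomerisation and ring closure, through self-dimerisation or through hydrolysis by traces of water followed by decarboxylation. The fallback sets out from 12 and avoids any free ketene in the ring closure. Refluxing 12 in methanol (Oikawa–Yonemitsu alcoholysis) should give the isolable β-keto ester methyl (±)-4-methoxy-3-oxo-4-{4-oxo-5-(prenyloxy)-6-[4-(prenyloxy)phenyl]-4H-pyran-2-yl}butanoate F1. Ring A is then closed by an anionic Claisen (Dieckmann-type) condensation with NaOMe or Mg(OMe)2 in MeOH/THF at 0 °C to rt. Deprotonation at C8 gives the extended enolate, C4a attacks the ester carbon C5, methoxide leaves and the ring aromatises. This is the known base-induced Claisen cyclisation of 3,5,7-tricarbonyl esters to acylphloroglucinols. The fallback returns to the route at 16.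

2. Step 6. The amide base may attack or open the pyranone instead of deprotonating C8, or the vinylogous β-keto acid may lose CO2 during work-up (this only regenerates 8). The fallback sets out from 7, skips steps 5 and 6, and reverses the polarity of C8. MnO2 in CH2Cl2 should oxidise the allylic-type alcohol to 4-oxo-5-(prenyloxy)-6-[4-(prenyloxy)phenyl]-4H-pyran-2-carbaldehyde F2. Chloroform with DBU should then add to give (±)-3-(prenyloxy)-2-[4-(prenyloxy)phenyl]-6-(2,2,2-trichloro-1-hydroxyethyl)-4H-pyran-4-one F3. A Jocic–Reeve reaction (KOH, MeOH, 0 °C to rt) passes through the gem-dichloroepoxide, methoxide opens it at C8, and the acyl chloride is hydrolysed. The methoxy group and the carboxyl group thus arrive together. The fallback returns to the route at 10.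

3. Step 4. Pd(0) may ionise the allylic C–O bond of the pyranone prenyl ether, with loss of the prenyl group, or the aqueous base may hydrolyse the vinylogous acyl bromide. The fallback sets out from 2 and 5 and keeps all prenyl groups out of the palladium step. Suzuki–Miyaura coupling of 2 with 5 should give 3-hydroxy-6-(hydroxymethyl)-2-(4-hydroxyphenyl)-4H-pyran-4-one F4. One double Williamson alkylation with 3 (K2CO3, DMF, rt) should then etherify the enolic and the phenolic OH but not the primary alcohol. This replaces steps 2 to 4 and returns to the route at 7.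

Further compounds
F1 | step 8 | methyl (±)-4-methoxy-3-oxo-4-{4-oxo-5-(prenyloxy)-6-[4-(prenyloxy)phenyl]-4H-pyran-2-yl}butanoate (racemic) | COC(C(=O)CC(=O)OC)c1cc(=O)c(OCC=C(C)C)c(-c2ccc(OCC=C(C)C)cc2)o1
F2 | step 6 | 4-oxo-5-(prenyloxy)-6-[4-(prenyloxy)phenyl]-4H-pyran-2-carbaldehyde | O=Cc1cc(=O)c(OCC=C(C)C)c(-c2ccc(OCC=C(C)C)cc2)o1
F3 | step 6 | (±)-3-(prenyloxy)-2-[4-(prenyloxy)phenyl]-6-(2,2,2-trichloro-1-hydroxyethyl)-4H-pyran-4-one (racemic) | OC(c1cc(=O)c(OCC=C(C)C)c(-c2ccc(OCC=C(C)C)cc2)o1)C(Cl)(Cl)Cl
F4 | step 4 | 3-hydroxy-6-(hydroxymethyl)-2-(4-hydroxyphenyl)-4H-pyran-4-one | OCc1cc(=O)c(O)c(-c2ccc(O)cc2)o1
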